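## Retrosynthetic overview

1. Target 33 ⇐ C3 acetylation and desilylation of macrocyclic alcohol 31. The ten-membered carbocycle is closed last, by Nozaki–Hiyama–Kishi addition of the C4 vinyl iodide to the C3 aldehyde (C3–C4 bond).
2. Seco-aldehyde 30 ⇐ O8 angeloylation and acetal unmasking of alcohol 25. 25 ⇐ CrCl2-mediated allylation (C7–C8 bond) of fragment A, bromomethyl butenolide 13 (C4–C7, C11–C13, C15), with fragment B, Z-enal 24 (C1–C3, C8–C10, C14). This step turns the butenolide into the trans α-methylene lactone and sets C7 and C8.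
3. 13 ⇐ but-2-yne-1,4-diol: directed hydroalumination/iodination (Z vinyl iodide), ProPhenol alkynylation with methyl propiolate (C6), vinylalumination/CH2O/lactonisation, Appel bromination.
4. 24 ⇐ acrolein dimethyl acetal: hydroboration/oxidation, ProPhenol alkynylation with ethyl propiolate (C1), Me2CuLi syn-carbocupration (Z C9=C10), reduction/oxidation.
5. Ring order: lactone ring first (as butenolide, step 6), carbocycle last (step 18).

Position labels used below: C12 lactone carbonyl, C13 exocyclic CH2 on C11, lactone oxygen on C6, C5=C4 (C15H2OH on C4), C3 (OAc), C2, C1 (OH), C10 (C14 methyl)=C9, C8 (angelate), C7.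

Assumption: (R,R)-ProPhenol is taken as the ligand antipode that gives the (S)-carbinols 8 and 20 (same facial sense in both); if the sense is opposite, (S,S)-ProPhenol is used in both steps.

## Route

Step 1
Reactants: 1 but-2-yne-1,4-diol
Product: 2 4-{[tert-butyl(diphenyl)silyl]oxy}but-2-yn-1-ol
Conditions: TBDPSCl (1 equiv), imidazole, 1 (3 equiv), DMF, 0 °C → rt
Reagents that add atoms: tert-butyl(chloro)diphenylsilane, CC(C)(C)[Si](Cl)(c1ccccc1)c1ccccc1
Why: Statistical monosilylation (silyl ether formation) of the symmetrical diol used in excess differentiates the two hydroxyls; no stereocentre is formed.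

Step 2
Reactants: 2 4-{[tert-butyl(diphenyl)silyl]oxy}but-2-yn-1-ol
Product: 4 (2Z)-4-{[tert-butyl(diphenyl)silyl]oxy}-3-iodobut-2-en-1-ol, via cyclic alkenylalanate 3 (not isolated)
Conditions: NaAlH2(OCH2CH2OMe)2, THF, 0 °C; then I2, THF, −78 °C
Reagents that add atoms: iodine, I-I
Why: Hydroxyl-directed trans-hydroalumination of the propargylic alcohol puts hydride on the proximal and aluminium on the distal alkyne carbon in a five-membered ring, and iodinolysis with retention fixes the Z geometry (I cis to CH2OH, the later C3/C6 cis relationship).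

Step 3
Reactants: 4 (2Z)-4-{[tert-butyl(diphenyl)silyl]oxy}-3-iodobut-2-en-1-ol
Product: 5 (2Z)-4-{[tert-butyl(diphenyl)silyl]oxy}-3-iodobut-2-enal
Conditions: MnO2 (excess), CH2Cl2, rt
Reagents that add atoms: none
Why: Chemoselective MnO2 allylic oxidation gives the enal without touching the vinyl iodide or the Z geometry.

Step 4
Reactants: 5 (2Z)-4-{[tert-butyl(diphenyl)silyl]oxy}-3-iodobut-2-enal + 6 methyl propiolate
Product: 8 methyl (4S,5Z)-7-{[tert-butyl(diphenyl)silyl]oxy}-4-hydroxy-6-iodohept-5-en-2-ynoate, via alkynylzinc 7 (not isolated)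
Conditions: Me2Zn (3 equiv), (R,R)-ProPhenol (20 mol %), Ph3PO (40 mol %), toluene, 0–4 °C
Reagents that add atoms: none
Why: Trost ProPhenol–zinc asymmetric alkynylation of an enal, a favourable substrate class; the chiral dinuclear zinc catalyst selects one aldehyde face and sets C6 (4S in 8).

Step 5
Reactants: 8 methyl (4S,5Z)-7-{[tert-butyl(diphenyl)silyl]oxy}-4-hydroxy-6-iodohept-5-en-2-ynoate
Product: 9 methyl (4S,5Z)-7-{[tert-butyl(diphenyl)silyl]oxy}-6-iodo-4-[(triethylsilyl)oxy]hept-5-en-2-ynoate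
Conditions: TESCl, imidazole, CH2Cl2, 0 °C
Reagents that add atoms: chlorotriethylsilane, CC[Si](Cl)(CC)CC
Why: Silyl ether formation masks the carbinol so that iBu2AlH is neither consumed nor misdirected in the next step; the stereocentre is untouched.

Step 6
Reactants: 9 methyl (4S,5Z)-7-{[tert-butyl(diphenyl)silyl]oxy}-6-iodo-4-[(triethylsilyl)oxy]hept-5-en-2-ynoate
Product: 12 (5R)-5-[(1Z)-3-{[tert-butyl(diphenyl)silyl]oxy}-2-iodoprop-1-en-1-yl]-3-(hydroxymethyl)furan-2(5H)-one, via alkenylalane 10 (not isolated), via hydroxymethyl dienoate 11 (not isolated)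
Conditions: iBu2AlH, NMO, THF, 0 °C; then CH2O (gas), −78 °C → rt; then 1 M HCl, THF/MeOH, rt
Reagents that add atoms: formaldehyde, C=O
Why: Amine-oxide-promoted 1,4-hydroalumination of the ynoate (vinylalumination) is syn, so the ester ends up cis to C6; aldol-type capture of formaldehyde with retention, then acid-induced desilylation and lactonisation, give the butenolide (first ring) without touching C6.

Step 7
Reactants: 12 (5R)-5-[(1Z)-3-{[tert-butyl(diphenyl)silyl]oxy}-2-iodoprop-1-en-1-yl]-3-(hydroxymethyl)furan-2(5H)-one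
Product: 13 (5R)-3-(bromomethyl)-5-[(1Z)-3-{[tert-butyl(diphenyl)silyl]oxy}-2-iodoprop-1-en-1-yl]furan-2(5H)-one
Conditions: CBr4, PPh3, CH2Cl2, 0 °C
Reagents that add atoms: tetrabromomethane, BrC(Br)(Br)Br
Why: Appel bromination of the primary allylic alcohol is neutral, so the base-sensitive γ-stereocentre of the butenolide is preserved.

Step 8
Reactants: 14 3,3-dimethoxyprop-1-ene
Product: 16 3,3-dimethoxypropan-1-ol, via alkylborane 15 (not isolated)
Conditions: 9-BBN, THF, 0 °C → rt; then NaOH, H2O2, H2O, 0 °C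
Reagents that add atoms: hydrogen peroxide, OO
Why: Anti-Markovnikov hydroboration–oxidation with the bulky borane gives the primary alcohol; no stereocentre is formed.

Step 9
Reactants: 16 3,3-dimethoxypropan-1-ol
Product: 17 3,3-dimethoxypropanal
Conditions: TEMPO (10 mol %), PhI(OAc)2, CH2Cl2, rt
Reagents that add atoms: none
Why: Oxoammonium (TEMPO/PhI(OAc)2) oxidation stops at the aldehyde under near-neutral conditions that spare the acetal; the labile aldehyde is used at once.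

Step 10
Reactants: 17 3,3-dimethoxypropanal + 18 ethyl propiolate
Product: 20 ethyl (4S)-4-hydroxy-6,6-dimethoxyhex-2-ynoate, via ethyl alkynylzinc 19 (not isolated)
Conditions: Me2Zn (3 equiv), (R,R)-ProPhenol (20 mol %), Ph3PO (40 mol %), toluene, 0–4 °C, slow addition of 17
Reagents that add atoms: none
Why: A second Trost ProPhenol–zinc alkynylation, here with the ethyl ester of propiolic acid, uses the same ligand antipode and the same facial sense and sets C1 (4S in 20).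

Step 11
Reactants: 20 ethyl (4S)-4-hydroxy-6,6-dimethoxyhex-2-ynoate
Product: 21 ethyl (4S)-4-{[tert-butyl(dimethyl)silyl]oxy}-6,6-dimethoxyhex-2-ynoate
Conditions: TBSCl, imidazole, DMF, rt
Reagents that add atoms: tert-butyl(chloro)dimethylsilane, CC(C)(C)[Si](C)(C)Cl
Why: Silyl ether formation protects O1 until the last step and blocks lactonisation of the Z-enoate formed next.

Step 12
Reactants: 21 ethyl (4S)-4-{[tert-butyl(dimethyl)silyl]oxy}-6,6-dimethoxyhex-2-ynoate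
Product: 22 ethyl (2Z,4S)-4-{[tert-butyl(dimethyl)silyl]oxy}-6,6-dimethoxy-3-methylhex-2-enoate
Conditions: Me2CuLi (from MeLi and CuI), THF, −78 °C; then MeOH/H2O, −78 °C
Reagents that add atoms: lithium dimethylcuprate, [Li+].C[Cu-]C
Why: Conjugate syn-carbocupration of the ynoate by the Gilman reagent and cold protonation of the alkenylcuprate give the Z-enoate (ester cis to C1), which is the Z C9=C10 bond with its C14 methyl.

Step 13
Reactants: 22 ethyl (2Z,4S)-4-{[tert-butyl(dimethyl)silyl]oxy}-6,6-dimethoxy-3-methylhex-2-enoate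
Product: 23 (2Z,4S)-4-{[tert-butyl(dimethyl)silyl]oxy}-6,6-dimethoxy-3-methylhex-2-en-1-ol
Conditions: iBu2AlH (2.2 equiv), CH2Cl2, −78 °C
Reagents that add atoms: none
Why: Hydride reduction of the enoate to the allylic alcohol at low temperature keeps the alkene geometry and the acetal.

Step 14
Reactants: 23 (2Z,4S)-4-{[tert-butyl(dimethyl)silyl]oxy}-6,6-dimethoxy-3-methylhex-2-en-1-ol
Product: 24 (2Z,4S)-4-{[tert-butyl(dimethyl)silyl]oxy}-6,6-dimethoxy-3-methylhex-2-enal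
Conditions: MnO2 (excess), CH2Cl2, rt
Reagents that add atoms: none
Why: MnO2 allylic oxidation gives the Z-enal under neutral conditions.

Step 15
Reactants: 13 (5R)-3-(bromomethyl)-5-[(1Z)-3-{[tert-butyl(diphenyl)silyl]oxy}-2-iodoprop-1-en-1-yl]furan-2(5H)-one + 24 (2Z,4S)-4-{[tert-butyl(dimethyl)silyl]oxy}-6,6-dimethoxy-3-methylhex-2-enal
Product: 25 (4S,5R)-5-[(1Z)-3-{[tert-butyl(diphenyl)silyl]oxy}-2-iodoprop-1-en-1-yl]-4-[(1R,2Z,4S)-4-{[tert-butyl(dimethyl)silyl]oxy}-1-hydroxy-6,6-dimethoxy-3-methylhex-2-en-1-yl]-3-methylideneoxolan-2-one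
Conditions: CrCl2 (nickel-free, 4 equiv), THF, 0 °C → rt
Reagents that add atoms: none
Why: Chromium-mediated Barbier-type (Nozaki–Hiyama) allylation: divalent chromium inserts only into the allylic C–Br bond (no nickel, so the vinyl iodide is inert), the allylchromium attacks through its γ-carbon C7 on the ring face anti to the C6 alkenyl group (trans lactone, C7), and a chair Zimmerman–Traxler transition state with ring-locked allyl geometry and equatorial aldehyde residue gives the anti C7/C8 relationship (C8) while the double bond moves to the exocyclic position.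

Step 16
Reactants: 25 (4S,5R)-5-[(1Z)-3-{[tert-butyl(diphenyl)silyl]oxy}-2-iodoprop-1-en-1-yl]-4-[(1R,2Z,4S)-4-{[tert-butyl(dimethyl)silyl]oxy}-1-hydroxy-6,6-dimethoxy-3-methylhex-2-en-1-yl]-3-methylideneoxolan-2-one + 26 angelic acid
Product: 28 (1R,2Z,4S)-4-{[tert-butyl(dimethyl)silyl]oxy}-1-[(2R,3S)-2-[(1Z)-3-{[tert-butyl(diphenyl)silyl]oxy}-2-iodoprop-1-en-1-yl]-4-methylidene-5-oxooxolan-3-yl]-6,6-dimethoxy-3-methylhex-2-en-1-yl (2Z)-2-methylbut-2-enoate, via mixed anhydride 27 (not isolated)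
Conditions: 26, 2,4,6-trichlorobenzoyl chloride, Et3N, toluene, rt; then 25, toluene, 80 °C
Reagents that add atoms: none
Why: Yamaguchi-type mixed-anhydride esterification without a nucleophilic catalyst acylates the only free hydroxyl and avoids angelate-to-tiglate isomerisation and lactone migration; no stereocentre is touched.

Step 17
Reactants: 28 (1R,2Z,4S)-4-{[tert-butyl(dimethyl)silyl]oxy}-1-[(2R,3S)-2-[(1Z)-3-{[tert-butyl(diphenyl)silyl]oxy}-2-iodoprop-1-en-1-yl]-4-methylidene-5-oxooxolan-3-yl]-6,6-dimethoxy-3-methylhex-2-en-1-yl (2Z)-2-methylbut-2-enoate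
Product: 30 (1R,2Z,4S)-4-{[tert-butyl(dimethyl)silyl]oxy}-1-[(2R,3S)-2-[(1Z)-3-{[tert-butyl(diphenyl)silyl]oxy}-2-iodoprop-1-en-1-yl]-4-methylidene-5-oxooxolan-3-yl]-3-methyl-6-oxohex-2-en-1-yl (2Z)-2-methylbut-2-enoate, via pyridinium salt 29 (not isolated)
Conditions: TESOTf, 2,4,6-collidine, CH2Cl2, 0 °C; then H2O
Reagents that add atoms: water, O
Why: Fujioka-type acetal cleavage (silyl triflate and collidine give a pyridinium N,O-acetal that water hydrolyses) unmasks the aldehyde at 0 °C under nearly neutral conditions, sparing the silyl ethers, the esters and the elimination-prone β-silyloxy aldehyde.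

Step 18
Reactants: 30 (1R,2Z,4S)-4-{[tert-butyl(dimethyl)silyl]oxy}-1-[(2R,3S)-2-[(1Z)-3-{[tert-butyl(diphenyl)silyl]oxy}-2-iodoprop-1-en-1-yl]-4-methylidene-5-oxooxolan-3-yl]-3-methyl-6-oxohex-2-en-1-yl (2Z)-2-methylbut-2-enoate
Product: 31 (3aS,4R,5Z,7S,9S,10Z,11aS)-7-{[tert-butyl(dimethyl)silyl]oxy}-10-({[tert-butyl(diphenyl)silyl]oxy}methyl)-9-hydroxy-6-methyl-3-methylidene-2-oxo-2,3,3a,4,7,8,9,11a-octahydrocyclodeca[b]furan-4-yl (2Z)-2-methylbut-2-enoate
Conditions: CrCl2 (10 equiv), NiCl2 (0.1 equiv), DMSO, rt, 2 mM, slow addition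
Reagents that add atoms: none
Why: Intramolecular Nozaki–Hiyama–Kishi reaction: zerovalent nickel inserts into the vinyl iodide, transmetalation gives an alkenyl–trivalent-chromium species that adds only to the aldehyde with retention of the Z geometry and closes the ten-membered ring; the C3 carbinol is expected 1,3-anti to the C1 silyloxy group (polar Evans-type induction in the cyclic transition state), and this is the least secure stereocentre.

Step 19
Reactants: 31 (3aS,4R,5Z,7S,9S,10Z,11aS)-7-{[tert-butyl(dimethyl)silyl]oxy}-10-({[tert-butyl(diphenyl)silyl]oxy}methyl)-9-hydroxy-6-methyl-3-methylidene-2-oxo-2,3,3a,4,7,8,9,11a-octahydrocyclodeca[b]furan-4-yl (2Z)-2-methylbut-2-enoate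
Product: 32 (3aS,4R,5Z,7S,9S,10Z,11aS)-9-acetoxy-7-{[tert-butyl(dimethyl)silyl]oxy}-10-({[tert-butyl(diphenyl)silyl]oxy}methyl)-6-methyl-3-methylidene-2-oxo-2,3,3a,4,7,8,9,11a-octahydrocyclodeca[b]furan-4-yl (2Z)-2-methylbut-2-enoate
Conditions: Ac2O, pyridine, DMAP (cat.), CH2Cl2, 0 °C → rt
Reagents that add atoms: acetic anhydride, CC(=O)OC(C)=O
Why: Acetylation of the only free hydroxyl, so the O1/O3/O15 differentiation needs no further selectivity; configuration is retained.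

Step 20
Reactants: 32 (3aS,4R,5Z,7S,9S,10Z,11aS)-9-acetoxy-7-{[tert-butyl(dimethyl)silyl]oxy}-10-({[tert-butyl(diphenyl)silyl]oxy}methyl)-6-methyl-3-methylidene-2-oxo-2,3,3a,4,7,8,9,11a-octahydrocyclodeca[b]furan-4-yl (2Z)-2-methylbut-2-enoate
Product: 33 (3aS,4R,5Z,7S,9S,10Z,11aS)-9-acetoxy-7-hydroxy-10-(hydroxymethyl)-6-methyl-3-methylidene-2-oxo-2,3,3a,4,7,8,9,11a-octahydrocyclodeca[b]furan-4-yl (2Z)-2-methylbut-2-enoate
Conditions: HF·pyridine, pyridine/THF, 0 °C → rt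
Reagents that add atoms: none
Why: Fluoride-mediated desilylation under buffered, mildly acidic conditions removes both silyl ethers without acetyl migration, lactone opening or conjugate addition to the methylene lactone.

## Compound list

1 | but-2-yne-1,4-diol | OCC#CCO | starting material
2 | 4-{[tert-butyl(diphenyl)silyl]oxy}but-2-yn-1-ol | OCC#CCO[Si](c1ccccc1)(c1ccccc1)C(C)(C)C | intermediate
3 | sodium 3-({[tert-butyl(diphenyl)silyl]oxy}methyl)-2,2-bis(2-methoxyethoxy)-2,5-dihydro-1,2-oxaaluminol-2-uide (cyclic alkenylalanate; not isolated) | [Na+].COCCO[Al-]1(OCCOC)OCC=C1CO[Si](c1ccccc1)(c1ccccc1)C(C)(C)C | intermediate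
4 | (2Z)-4-{[tert-butyl(diphenyl)silyl]oxy}-3-iodobut-2-en-1-ol | OC/C=C(\I)CO[Si](c1ccccc1)(c1ccccc1)C(C)(C)C | intermediate
5 | (2Z)-4-{[tert-butyl(diphenyl)silyl]oxy}-3-iodobut-2-enal | O=C/C=C(\I)CO[Si](c1ccccc1)(c1ccccc1)C(C)(C)C | intermediate
6 | methyl prop-2-ynoate (methyl propiolate) | C#CC(=O)OC | starting material
7 | methyl 3-(methylzincio)prop-2-ynoate (alkynylzinc; not isolated) | C[Zn]C#CC(=O)OC | intermediate
8 | methyl (4S,5Z)-7-{[tert-butyl(diphenyl)silyl]oxy}-4-hydroxy-6-iodohept-5-en-2-ynoate | COC(=O)C#C[C@@H](O)/C=C(\I)CO[Si](c1ccccc1)(c1ccccc1)C(C)(C)C | intermediate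
9 | methyl (4S,5Z)-7-{[tert-butyl(diphenyl)silyl]oxy}-6-iodo-4-[(triethylsilyl)oxy]hept-5-en-2-ynoate | COC(=O)C#C[C@@H](O[Si](CC)(CC)CC)/C=C(\I)CO[Si](c1ccccc1)(c1ccccc1)C(C)(C)C | intermediate
10 | methyl (2E,4R,5Z)-2-[bis(2-methylpropyl)alumanyl]-7-{[tert-butyl(diphenyl)silyl]oxy}-6-iodo-4-[(triethylsilyl)oxy]hepta-2,5-dienoate (alkenylalane; not isolated) | COC(=O)/C(=C\[C@@H](O[Si](CC)(CC)CC)/C=C(\I)CO[Si](c1ccccc1)(c1ccccc1)C(C)(C)C)[Al](CC(C)C)CC(C)C | intermediate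
11 | methyl (2Z,4R,5Z)-7-{[tert-butyl(diphenyl)silyl]oxy}-2-(hydroxymethyl)-6-iodo-4-[(triethylsilyl)oxy]hepta-2,5-dienoate (not isolated) | COC(=O)/C(CO)=C\[C@@H](O[Si](CC)(CC)CC)/C=C(\I)CO[Si](c1ccccc1)(c1ccccc1)C(C)(C)C | intermediate
12 | (5R)-5-[(1Z)-3-{[tert-butyl(diphenyl)silyl]oxy}-2-iodoprop-1-en-1-yl]-3-(hydroxymethyl)furan-2(5H)-one | OCC1=C[C@H](/C=C(\I)CO[Si](c2ccccc2)(c2ccccc2)C(C)(C)C)OC1=O | intermediate
13 | (5R)-3-(bromomethyl)-5-[(1Z)-3-{[tert-butyl(diphenyl)silyl]oxy}-2-iodoprop-1-en-1-yl]furan-2(5H)-one (fragment A) | BrCC1=C[C@H](/C=C(\I)CO[Si](c2ccccc2)(c2ccccc2)C(C)(C)C)OC1=O | intermediate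
14 | 3,3-dimethoxyprop-1-ene (acrolein dimethyl acetal) | C=CC(OC)OC | starting material
15 | 9-(3,3-dimethoxypropyl)-9-borabicyclo[3.3.1]nonane (not isolated) | COC(OC)CCB1C2CCCC1CCC2 | intermediate
16 | 3,3-dimethoxypropan-1-ol | OCCC(OC)OC | intermediate
17 | 3,3-dimethoxypropanal | O=CCC(OC)OC | intermediate
18 | ethyl prop-2-ynoate (ethyl propiolate) | C#CC(=O)OCC | starting material
19 | ethyl 3-(methylzincio)prop-2-ynoate (ethyl alkynylzinc; not isolated) | C[Zn]C#CC(=O)OCC | intermediate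
20 | ethyl (4S)-4-hydroxy-6,6-dimethoxyhex-2-ynoate | CCOC(=O)C#C[C@@H](O)CC(OC)OC | intermediate
21 | ethyl (4S)-4-{[tert-butyl(dimethyl)silyl]oxy}-6,6-dimethoxyhex-2-ynoate | CCOC(=O)C#C[C@@H](O[Si](C)(C)C(C)(C)C)CC(OC)OC | intermediate
22 | ethyl (2Z,4S)-4-{[tert-butyl(dimethyl)silyl]oxy}-6,6-dimethoxy-3-methylhex-2-enoate | CCOC(=O)/C=C(/C)[C@@H](O[Si](C)(C)C(C)(C)C)CC(OC)OC | intermediate
23 | (2Z,4S)-4-{[tert-butyl(dimethyl)silyl]oxy}-6,6-dimethoxy-3-methylhex-2-en-1-ol | OC/C=C(/C)[C@@H](O[Si](C)(C)C(C)(C)C)CC(OC)OC | intermediate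
24 | (2Z,4S)-4-{[tert-butyl(dimethyl)silyl]oxy}-6,6-dimethoxy-3-methylhex-2-enal (fragment B) | O=C/C=C(/C)[C@@H](O[Si](C)(C)C(C)(C)C)CC(OC)OC | intermediate
25 | (4S,5R)-5-[(1Z)-3-{[tert-butyl(diphenyl)silyl]oxy}-2-iodoprop-1-en-1-yl]-4-[(1R,2Z,4S)-4-{[tert-butyl(dimethyl)silyl]oxy}-1-hydroxy-6,6-dimethoxy-3-methylhex-2-en-1-yl]-3-methylideneoxolan-2-one | C=C1C(=O)O[C@@H](/C=C(\I)CO[Si](c2ccccc2)(c2ccccc2)C(C)(C)C)[C@@H]1[C@H](O)/C=C(/C)[C@@H](O[Si](C)(C)C(C)(C)C)CC(OC)OC | intermediate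
26 | (2Z)-2-methylbut-2-enoic acid (angelic acid) | C/C=C(/C)C(=O)O | starting material
27 | (2Z)-2-methylbut-2-enoic 2,4,6-trichlorobenzoic anhydride (not isolated) | C/C=C(/C)C(=O)OC(=O)c1c(Cl)cc(Cl)cc1Cl | intermediate
28 | (1R,2Z,4S)-4-{[tert-butyl(dimethyl)silyl]oxy}-1-[(2R,3S)-2-[(1Z)-3-{[tert-butyl(diphenyl)silyl]oxy}-2-iodoprop-1-en-1-yl]-4-methylidene-5-oxooxolan-3-yl]-6,6-dimethoxy-3-methylhex-2-en-1-yl (2Z)-2-methylbut-2-enoate | C=C1C(=O)O[C@@H](/C=C(\I)CO[Si](c2ccccc2)(c2ccccc2)C(C)(C)C)[C@@H]1[C@H](OC(=O)/C(C)=C\C)/C=C(/C)[C@@H](O[Si](C)(C)C(C)(C)C)CC(OC)OC | intermediate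
29 | 2,4,6-trimethylpyridinium N,O-acetal triflate of 28: one OMe of the dimethyl acetal replaced by N-linked 2,4,6-trimethylpyridinium; epimers at that carbon (not isolated) | C=C1C(=O)O[C@@H](/C=C(\I)CO[Si](c2ccccc2)(c2ccccc2)C(C)(C)C)[C@@H]1[C@H](OC(=O)/C(C)=C\C)/C=C(/C)[C@@H](O[Si](C)(C)C(C)(C)C)CC(OC)[n+]1c(C)cc(C)cc1C.[O-]S(=O)(=O)C(F)(F)F | intermediate
30 | (1R,2Z,4S)-4-{[tert-butyl(dimethyl)silyl]oxy}-1-[(2R,3S)-2-[(1Z)-3-{[tert-butyl(diphenyl)silyl]oxy}-2-iodoprop-1-en-1-yl]-4-methylidene-5-oxooxolan-3-yl]-3-methyl-6-oxohex-2-en-1-yl (2Z)-2-methylbut-2-enoate | C=C1C(=O)O[C@@H](/C=C(\I)CO[Si](c2ccccc2)(c2ccccc2)C(C)(C)C)[C@@H]1[C@H](OC(=O)/C(C)=C\C)/C=C(/C)[C@@H](O[Si](C)(C)C(C)(C)C)CC=O | intermediate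
31 | (3aS,4R,5Z,7S,9S,10Z,11aS)-7-{[tert-butyl(dimethyl)silyl]oxy}-10-({[tert-butyl(diphenyl)silyl]oxy}methyl)-9-hydroxy-6-methyl-3-methylidene-2-oxo-2,3,3a,4,7,8,9,11a-octahydrocyclodeca[b]furan-4-yl (2Z)-2-methylbut-2-enoate | C=C1C(=O)O[C@H]2/C=C(/CO[Si](c3ccccc3)(c3ccccc3)C(C)(C)C)[C@@H](O)C[C@H](O[Si](C)(C)C(C)(C)C)/C(C)=C\[C@@H](OC(=O)/C(C)=C\C)[C@H]12 | intermediate
32 | (3aS,4R,5Z,7S,9S,10Z,11aS)-9-acetoxy-7-{[tert-butyl(dimethyl)silyl]oxy}-10-({[tert-butyl(diphenyl)silyl]oxy}methyl)-6-methyl-3-methylidene-2-oxo-2,3,3a,4,7,8,9,11a-octahydrocyclodeca[b]furan-4-yl (2Z)-2-methylbut-2-enoate | C=C1C(=O)O[C@H]2/C=C(/CO[Si](c3ccccc3)(c3ccccc3)C(C)(C)C)[C@@H](OC(C)=O)C[C@H](O[Si](C)(C)C(C)(C)C)/C(C)=C\[C@@H](OC(=O)/C(C)=C\C)[C@H]12 | intermediate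
33 | (3aS,4R,5Z,7S,9S,10Z,11aS)-9-acetoxy-7-hydroxy-10-(hydroxymethyl)-6-methyl-3-methylidene-2-oxo-2,3,3a,4,7,8,9,11a-octahydrocyclodeca[b]furan-4-yl (2Z)-2-methylbut-2-enoate (CNP0153210.4) | C=C1C(=O)O[C@H]2/C=C(/CO)[C@@H](OC(C)=O)C[C@H](O)/C(C)=C\[C@@H](OC(=O)/C(C)=C\C)[C@H]12 | target

## Step count and risks

Total step count: 20. Longest linear sequence: 13 steps (steps 1–7 or steps 8–14, followed by steps 15–20).

Steps most likely to fail:

**Step 6** (1,4-hydroalumination may over-reduce the ester or capture formaldehyde poorly). The fallback sets out from 5 and comes back at 13, replacing steps 4–7. Enantioselective vinylation of 5 with (CH2=CH)2Zn and a chiral amino-alcohol ligand such as (+)-MIB (antipode chosen for the 3R alcohol) gives (3R,4Z)-6-{[tert-butyl(diphenyl)silyl]oxy}-5-iodohexa-1,4-dien-3-ol F1. Esterification with 2-(bromomethyl)prop-2-enoic acid (diisopropylcarbodiimide, CH2Cl2, 0 °C) gives (3R,4Z)-6-{[tert-butyl(diphenyl)silyl]oxy}-5-iodohexa-1,4-dien-3-yl 2-(bromomethyl)prop-2-enoate F2. Ring-closing metathesis of the two terminal alkenes with the second-generation Grubbs catalyst (toluene, 80 °C) closes the butenolide and gives 13; the trisubstituted vinyl iodide does not take part.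

**Step 15** (wrong simple diastereoselectivity, attack through the CH2 terminus, or lactone migration through the chromium alkoxide). The fallback sets out from 9 and comes back at 25, using boron in place of chromium. The alkenylalane generated as in step 6 is trapped with 2-(iodomethyl)-4,4,5,5-tetramethyl-1,3,2-dioxaborolane instead of formaldehyde to give methyl (2Z,4R,5Z)-7-{[tert-butyl(diphenyl)silyl]oxy}-6-iodo-2-[(4,4,5,5-tetramethyl-1,3,2-dioxaborolan-2-yl)methyl]-4-[(triethylsilyl)oxy]hepta-2,5-dienoate F3. PPTS in MeOH removes the triethylsilyl group with lactonisation to (5R)-5-[(1Z)-3-{[tert-butyl(diphenyl)silyl]oxy}-2-iodoprop-1-en-1-yl]-3-[(4,4,5,5-tetramethyl-1,3,2-dioxaborolan-2-yl)methyl]furan-2(5H)-one F4. Heating F4 with enal 24 in toluene (80 °C) gives an allylboration through a closed six-membered transition state with a configurationally fixed allylboronate (same anti, trans outcome), and mild hydrolysis of the borate gives 25.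

**Step 18** (the macrocyclic transition state may give the C3 epimer or a mixture). The fallback sets out from 30 and comes back at 32. The cyclisation is run as in step 18, and the epimer (3aS,4R,5Z,7S,9R,10Z,11aS)-7-{[tert-butyl(dimethyl)silyl]oxy}-10-({[tert-butyl(diphenyl)silyl]oxy}methyl)-9-hydroxy-6-methyl-3-methylidene-2-oxo-2,3,3a,4,7,8,9,11a-octahydrocyclodeca[b]furan-4-yl (2Z)-2-methylbut-2-enoate F5 is separated. Mitsunobu reaction of F5 with acetic acid (PPh3, diisopropyl azodicarboxylate, toluene, 0 °C) inverts ring position 9 and installs the acetate in one operation to give 32, so both epimers converge.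

## Further compounds

F1 | step 6 | (3R,4Z)-6-{[tert-butyl(diphenyl)silyl]oxy}-5-iodohexa-1,4-dien-3-ol | C=C[C@@H](O)/C=C(\I)CO[Si](c1ccccc1)(c1ccccc1)C(C)(C)C
F2 | step 6 | (3R,4Z)-6-{[tert-butyl(diphenyl)silyl]oxy}-5-iodohexa-1,4-dien-3-yl 2-(bromomethyl)prop-2-enoate | C=C(CBr)C(=O)O[C@H](C=C)/C=C(\I)CO[Si](c1ccccc1)(c1ccccc1)C(C)(C)C
F3 | step 15 | methyl (2Z,4R,5Z)-7-{[tert-butyl(diphenyl)silyl]oxy}-6-iodo-2-[(4,4,5,5-tetramethyl-1,3,2-dioxaborolan-2-yl)methyl]-4-[(triethylsilyl)oxy]hepta-2,5-dienoate | COC(=O)/C(CB1OC(C)(C)C(C)(C)O1)=C\[C@@H](O[Si](CC)(CC)CC)/C=C(\I)CO[Si](c1ccccc1)(c1ccccc1)C(C)(C)C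
F4 | step 15 | (5R)-5-[(1Z)-3-{[tert-butyl(diphenyl)silyl]oxy}-2-iodoprop-1-en-1-yl]-3-[(4,4,5,5-tetramethyl-1,3,2-dioxaborolan-2-yl)methyl]furan-2(5H)-one | CC1(C)OB(CC2=C[C@H](/C=C(\I)CO[Si](c3ccccc3)(c3ccccc3)C(C)(C)C)OC2=O)OC1(C)C
F5 | step 18 | (3aS,4R,5Z,7S,9R,10Z,11aS)-7-{[tert-butyl(dimethyl)silyl]oxy}-10-({[tert-butyl(diphenyl)silyl]oxy}methyl)-9-hydroxy-6-methyl-3-methylidene-2-oxo-2,3,3a,4,7,8,9,11a-octahydrocyclodeca[b]furan-4-yl (2Z)-2-methylbut-2-enoate | C=C1C(=O)O[C@H]2/C=C(/CO[Si](c3ccccc3)(c3ccccc3)C(C)(C)C)[C@H](O)C[C@H](O[Si](C)(C)C(C)(C)C)/C(C)=C\[C@@H](OC(=O)/C(C)=C\C)[C@H]12
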